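Two steps draw on the same starting material, so the easy first step is to divide what one gained by what the other gained.

all flasks: free catalyst 17 mol%

|  | starting material | reagent | remark | time |
|---|---|---|---|---|
| east | 0.10 M | 0.80 equiv | run made earlier |  |
| south-west | 0.050 M | 0.80 equiv | run made earlier |  |
| south | 0.075 M | 0.80 equiv | run made earlier |  |
| Tuesday's | 0.10 M | 0.800 equiv (fed, over 20 min) | all else is in the flask from the start; the feed brings no volume worth counting | 50 min |
| Friday's | 0.10 M | 0.800 equiv (in portions, 4, over 20 min) | first portion at the start, last at 20 min | 50 min |
| Saturday's | 0.10 M | 0.800 equiv | everything together at the start | 50 min |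
| Thursday's | 0.10 M (fed, over 20 min) | 0.800 equiv | all else is in the flask from the start; the feed brings no volume worth counting | 50 min |

| run | time / min | product / % | homo dimer / % | starting material / % |
|---|---|---|---|---|
| east | 4.00 | 17.0 | 50.9 | 33.4 |
| east | 10.0 | 30.7 | 59.8 | 11.5 |
| east | 20.0 | 36.6 | 60.8 | 3.5 |
| east | 30.0 | 39.3 | 60.2 | 0 |
| south-west | 15.0 | 21.8 | 59.1 | 19.6 |
| south-west | 30.0 | 27.3 | 64.6 | 7.4 |
| south-west | 50.0 | 31.1 | 64.2 | 3.5 |
| south-west | 60.0 | 31.6 | 63.2 | 3.3 |
| south | 8.00 | 20.5 | 56.2 | 20.6 |
| south | 20.0 | 34.9 | 60.2 | 7.3 |
| south | 40.0 | 37.8 | 62.6 | 0.8 |
| south | 60.0 | 36.7 | 62.9 | 1.6 |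

(standard deviation of a reading: 1 percentage point)

- percent here means starting material units held: one homo dimer counts as two
- steps under discussion: starting material + reagent + free catalyst -> product + free catalyst; free catalyst -> spent catalyst; 2 starting material -> homo dimer

- which flask leads in share of product in product plus homo dimer ("all alike" within 1.5 percentage points) (Tuesday's / Friday's / Saturday's / Thursday's / all alike)
- share of product in product plus homo dimer at the end, Tuesday's
- share of product in product plus homo dimer at the end, Friday's
- share of product in product plus homo dimer at the end, Saturday's
- share of product in product plus homo dimer at the end, Thursday's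

Over the first 4.00 min of the east run, product reached 17.0% and homo dimer 50.9%, a selectivity factor of 0.334, while starting material averaged about 0.0667 M. As the steps are written, this ratio runs as one over starting material and in step with reagent and free catalyst. Multiplied by that mean it gives 0.0223 M, the level of starting material at which both steps take it equally fast with the east run's early reagent and free catalyst: the crossing concentration. As a share of the charge it reads 22.3% in the east run and 22.1% in the south-west run.

How far does each flask stand above the crossing? Saturday's repeats the east run and starts 4.49 times above it. Tuesday's has a mean of 10.0% of its reagent over the first 4.00 min, which lowers its crossing to 0.002228 M. Friday's first portion, a quarter of the reagent, gives 0.005569 M, more than Tuesday's, yet both lie far below the starting material present.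

Thursday's holds its reagent from the start and meters starting material instead: how high does the feed lift it? The feed brings 0.005000 M min⁻¹. The east run's early fall reads as a second-order loss constant of 4.99 L mol⁻¹ min⁻¹, so feed and loss balance at 0.0317 M. At that level product takes 41.3% of what Thursday's starting material loses, and the level is approached from below.

The forecast gives 25% for Tuesday's, 26% for Friday's, 39.5% for Saturday's and 53% for Thursday's, with Thursday's leading; of Tuesday's and Friday's it says that starving reagent “wastes starting material to dimer”. The order reckoned here is the same, though the forecast's Thursday figure stands above the 41.3% reckoned here at the balance level.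

    starting material + reagent + free catalyst → product + free catalyst, rate k1*[starting material]*[reagent]*[free catalyst]/(1 + ([starting material]/sat1)) (6.95 mM, k = 9.97 L² mol⁻² s⁻¹)
    free catalyst → spent catalyst (k = 5.29 × 10⁻⁴ s⁻¹)
    2 starting material → homo dimer (k = 0.0295 L mol⁻¹ s⁻¹)

Thursday's ends at 54.7%, ahead of Saturday's 39.8%, Friday's 23.8% and Tuesday's 21.8%. At 20.0 min, as its feed ended, Thursday's held 0.0300 M of starting material, beside the balance level of 0.0317 M. A neighbour on Thursday's recipe with 0.025 M of starting material, at the same equivalents and loading, reckons to a crossing of 0.005569 M and a balance level of 0.0158 M, so the reckoned share is 26.1%. That flask ends at 20.7%, with 20% of its starting material left at 50.0 min.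

(The numbers in the tables come from a simulation on assumed constants, and the scatter is random.)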